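**Plan**

- Retrosynthesis: C7=C8 is cut to a ring C10 phenyl sulfone (C7 as nucleophile) and a C30 allylic bromide. C7'=C8' is cut by a Wittig disconnection to crocetindial (C8–C8') and a geranyl ylide. The C3 and C4 oxygens are then taken off through the ring 3,4-olefin, and the ring bond C1–C6 is cut last.
- Enabling feature: ring carbons C1–C6 with methyls C16 and C17 on C1 and C18 on C5 are the cyclised counterpart of the open terminus C1'–C6' with C16', C17' and C18'. Geraniol therefore serves for both ends, and the only ring of the target is closed at C1–C6 by a proton-initiated cation–olefin cyclisation of geranyl phenyl sulfone.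
- Forward order: the ring is made first (step 3), then the ring diene and the C3/C4 oxygens. Separately, geranyl ylide and crocetindial give the C30 unit. C7–C8 is joined by sulfone alkylation, C7=C8 is unveiled by loss of sulfinate, and the silyl groups come off last.
- Stereochemistry: C3 and C4 both come from a Jacobsen–Katsuki epoxidation of the ring cis-olefin C3=C4, carried into the cis-diol with retention by CO2 insertion (double inversion at C4). Olefin geometry comes from geraniol and crocetindial, and the two new disubstituted olefins settle as E.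

Key step: step 3

Remark: atoms carry carotenoid numbers throughout (ring C1–C6 with C16/C17 on C1 and C18 on C5, C7 on C6, primed numbers for the open-chain half), and crocetindial is taken as the purchasable all-E C20 dialdehyde.

**Route**

Step 1
Reactants: 1 geraniol
Product: 2 geranyl bromide
Conditions: PBr3 (0.4 equiv), pyridine (0.1 equiv), Et2O, −10 °C
Reagents that add atoms: phosphorus tribromide, BrP(Br)Br
Why: Bromide displaces the phosphite ester of the primary allylic alcohol by SN2 at low temperature (alcohol-to-bromide substitution), so the 2E olefin and the position of the double bond are kept.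

Step 2
Reactants: 2 geranyl bromide; 3 sodium benzenesulfinate
Product: 4 geranyl phenyl sulfone
Conditions: DMF, 20 °C
Reagents that add atoms: none
Why: SN2 S-alkylation of the ambident sulfinate by a soft primary allylic bromide in a dipolar aprotic solvent gives the sulfone and not the sulfinate ester, and the E olefin is not touched.

Step 3
Reactants: 4 geranyl phenyl sulfone
Product: 5 β-cyclogeranyl phenyl sulfone
Conditions: conc H2SO4 (3 equiv), AcOH, 10 → 20 °C; ice-water quench, recrystallisation
Reagents that add atoms: none
Why: Protonation of the terminal olefin at C2 gives the tertiary C1 cation, the C5=C6 olefin attacks it through C6 to make the C1–C6 bond, and the tertiary C5 cation so formed sheds the proton on C6 to leave the tetrasubstituted C5=C6 olefin. The closest known reaction type is the Brønsted acid cation–olefin cyclisation of geranyl derivatives and of pseudoionone to the trimethylcyclohexene ring. The six-membered ring closes 6-endo-trig with respect to the C5=C6 olefin through a chair-like arrangement. No stereocentre is formed, because C1 carries two methyl groups and C5 and C6 end up sp2. The step needs protonation of C1=C2 in preference to C5=C6, which the electron-withdrawing sulfonylmethyl group on C6 secures. It also needs the C5=C6 olefin and not the C4=C5 or exocyclic isomer, which equilibration through the common C5 cation in strong acid should secure, with any residual isomer removed by crystallisation of the acid-stable sulfone.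

Step 4
Reactants: 5 β-cyclogeranyl phenyl sulfone
Product: 7 3,4-didehydro-β-cyclogeranyl phenyl sulfone, via 4-bromo sulfone 6 (not isolated)
Conditions: NBS (1.05 equiv), AIBN (2 mol %), PhCF3, 80 °C; then 2,4,6-collidine (3 equiv), 90 °C
Reagents that add atoms: none
Why: Wohl–Ziegler bromination should pick the secondary ring allylic hydrogen at C4 (the C7 hydrogens are deactivated towards the electrophilic bromine atom by the sulfonyl group), and E2 loss of HBr across C3–C4 with a weak hindered amine then gives the conjugated ring diene, which cannot aromatise because C1 is quaternary.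

Step 5
Reactants: 7 3,4-didehydro-β-cyclogeranyl phenyl sulfone
Product: 8 (3R,4S)-3,4-epoxy-β-cyclogeranyl phenyl sulfone
Conditions: [(S,S)-N,N'-bis(3,5-di-tert-butylsalicylidene)cyclohexane-1,2-diaminato]manganese chloride (4 mol %), 4-phenylpyridine N-oxide (20 mol %), aq NaOCl (Na2HPO4 buffer, pH 11.3), CH2Cl2, 0 °C
Reagents that add atoms: sodium hypochlorite, [Na+].[O-]Cl
Why: The Jacobsen–Katsuki epoxidation, for which a ring cis-olefin conjugated to a second π-bond is the best substrate class, should oxidise only the disubstituted C3=C4 bond (C5=C6 is tetrasubstituted and hindered), and with the C5=C6 unit playing the part that the arene plays in indene or chromenes the (S,S) complex should deliver oxygen to the face that makes C3 R and C4 S.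

Step 6
Reactants: 8 (3R,4S)-3,4-epoxy-β-cyclogeranyl phenyl sulfone
Product: 9 (3R,4S)-3,4-carbonyldioxy-β-cyclogeranyl phenyl sulfone (cis-fused cyclic carbonate)
Conditions: Pd(PPh3)4 (5 mol %), CO2 (1 atm), THF, 0 → 20 °C
Reagents that add atoms: carbon dioxide, O=C=O
Why: Zerovalent palladium opens the strained vinyl epoxide at the allylic C4–O bond with inversion, the freed C3 alkoxide takes up CO2, and the carbonate oxygen closes on C4 of the π-allyl complex from the face opposite to palladium (palladium-catalysed vinyl epoxide–CO2 cycloaddition), so that two inversions give the cis-fused five-membered carbonate with C3 untouched and C4 retained.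

Step 7
Reactants: 9 cyclic carbonate
Product: 10 (3R,4S)-3,4-dihydroxy-β-cyclogeranyl phenyl sulfone
Conditions: K2CO3 (0.2 equiv), MeOH, 20 °C
Reagents that add atoms: none
Why: Base-catalysed transesterification attacks only the carbonyl carbon, so both ring C–O bonds and the (3R,4S) cis arrangement are kept while the carbonyl group leaves as dimethyl carbonate.

Step 8
Reactants: 10 (3R,4S)-diol sulfone
Product: 11 (3R,4S)-3,4-bis(tert-butyldimethylsilyloxy)-β-cyclogeranyl phenyl sulfone
Conditions: TBSOTf (2.6 equiv), 2,6-lutidine (4 equiv), CH2Cl2, −20 → 20 °C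
Reagents that add atoms: tert-butyldimethylsilyl trifluoromethanesulfonate, CC(C)(C)[Si](C)(C)OS(=O)(=O)C(F)(F)F
Why: The silyl triflate converts both hindered secondary hydroxyls into silyl ethers without touching a C–O bond, and these ethers withstand organolithium and alkoxide bases and are later removed by fluoride instead of acid, which the allylic C4 oxygen of the final polyene would not tolerate.

Step 9
Reactants: 2 geranyl bromide
Product: 12 geranyltriphenylphosphonium bromide
Conditions: PPh3 (1.05 equiv), toluene, 20 °C
Reagents that add atoms: triphenylphosphine, c1ccc(cc1)P(c1ccccc1)c1ccccc1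
Why: Quaternisation of triphenylphosphine by the primary allylic bromide (SN2 phosphonium salt formation) should give the crystalline salt with the E olefin unchanged.

Step 10
Reactants: 12 geranyltriphenylphosphonium bromide; 13 crocetindial
Product: 15 apo-8'-lycopenal (all-E C30 aldehyde), via geranyl ylide 14 (not isolated)
Conditions: 12, n-BuLi (1.0 equiv), THF, −78 → −30 °C; added slowly to 13 (3 equiv), THF/CH2Cl2, −30 → 20 °C; then heptane, reflux (Z→E), crystallisation
Reagents that add atoms: none
Why: Wittig olefination of one aldehyde group, favoured statistically by the excess of dialdehyde, forms C7'=C8', whose Z/E mixture should equilibrate thermally to the all-E isomer because this disubstituted bond is unhindered, while the trisubstituted C5'=C6' bond of the allylic ylide keeps its E geometry at low temperature.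

Step 11
Reactants: 15 apo-8'-lycopenal
Product: 16 apo-8'-lycopenol (all-E C30 allylic alcohol)
Conditions: NaBH4 (0.5 equiv), THF/EtOH, 0 °C, dark
Reagents that add atoms: none
Why: Borohydride reduction of the conjugated aldehyde proceeds by 1,2-addition and leaves the polyene untouched.

Step 12
Reactants: 16 apo-8'-lycopenol
Product: 17 apo-8'-lycopenyl bromide (all-E C30 allylic bromide)
Conditions: PBr3 (0.4 equiv), pyridine (0.1 equiv), Et2O/THF, −30 °C, dark; cold aq NaHCO3 wash, dried at −20 °C, solution used at once
Reagents that add atoms: phosphorus tribromide, BrP(Br)Br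
Why: Low-temperature displacement of the phosphite ester by bromide at the primary allylic carbon (alcohol-to-bromide substitution) should give the labile polyenyl bromide in the way known for retinol-type alcohols, provided the solution is kept cold, dark, acid-free and is not stored.

Step 13
Reactants: 11 bis-silyl sulfone (1.1 equiv); 17 apo-8'-lycopenyl bromide
Product: 19 (3R,4S)-3,4-bis(tert-butyldimethylsilyloxy)-7-phenylsulfonyl-7,8-dihydro-β,ψ-carotene (C7 epimers), via lithiated sulfone 18 (not isolated)
Conditions: 11, n-BuLi (1.05 equiv), THF, −78 °C; then 17 in THF, −78 → −40 °C, dark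
Reagents that add atoms: none
Why: The lithiated allylic sulfone reacts at its α-carbon C7 with the primary allylic bromide by SN2 (alkylation stage of the Julia sulfone route to olefins) to form C7–C8, the new C7 centre arises as an epimer mixture that is erased in the next step, and at −78 °C the carbanion is not expected to expel the C4 silyloxy group.

Step 14
Reactants: 19 C40 sulfone
Product: 20 (3R,4S)-3,4-bis(tert-butyldimethylsilyloxy)-β,ψ-carotene (all-E)
Conditions: KOtBu (3 equiv), THF, −20 → 0 °C, dark, argon
Reagents that add atoms: none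
Why: Base-induced 1,2-elimination of benzenesulfinate (dehydrosulfonylation stage of the Julia sequence) removes a C8 hydrogen acidified by the adjoining nonaene and expels the C7 sulfonyl group, and the C7=C8 olefin should form as the E isomer because the Z isomer would press the chain against the ring methyl groups.

Step 15
Reactants: 20 bis-silyl carotenoid
Product: 21 (3R,4S)-β,ψ-carotene-3,4-diol (all-E), the target
Conditions: TBAF (4 equiv), THF, 0 → 20 °C, dark, argon; crystallisation
Reagents that add atoms: none
Why: Fluoride desilylation cleaves both Si–O bonds under non-acidic conditions, so the allylic C4–O bond is not ionised and the (3R,4S) cis-diol and the all-E polyene stay as they are.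

**Compound list**

1 | geraniol, (2E)-3,7-dimethylocta-2,6-dien-1-ol | CC(C)=CCC/C(C)=C/CO | starting material
2 | geranyl bromide, (2E)-1-bromo-3,7-dimethylocta-2,6-diene | CC(C)=CCC/C(C)=C/CBr | intermediate
3 | sodium benzenesulfinate | [Na+].[O-]S(=O)c1ccccc1 | starting material
4 | geranyl phenyl sulfone, (2E)-3,7-dimethylocta-2,6-dienyl phenyl sulfone | CC(C)=CCC/C(C)=C/CS(=O)(=O)c1ccccc1 | intermediate
5 | β-cyclogeranyl phenyl sulfone, (2,6,6-trimethylcyclohex-1-enyl)methyl phenyl sulfone | CC1=C(CS(=O)(=O)c2ccccc2)C(C)(C)CCC1 | intermediate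
6 | racemic 4-bromo-β-cyclogeranyl phenyl sulfone, (3-bromo-2,6,6-trimethylcyclohex-1-enyl)methyl phenyl sulfone | CC1=C(CS(=O)(=O)c2ccccc2)C(C)(C)CCC1Br | intermediate (not isolated)
7 | 3,4-didehydro-β-cyclogeranyl phenyl sulfone, (2,6,6-trimethylcyclohexa-1,3-dienyl)methyl phenyl sulfone | CC1=C(CS(=O)(=O)c2ccccc2)C(C)(C)CC=C1 | intermediate
8 | (3R,4S)-3,4-epoxy-β-cyclogeranyl phenyl sulfone, (1S,6R)-2,4,4-trimethyl-3-(phenylsulfonylmethyl)-7-oxabicyclo[4.1.0]hept-2-ene | O=S(=O)(CC1=C(C)[C@@H]2O[C@@H]2CC1(C)C)c1ccccc1 | intermediate
9 | (3R,4S)-3,4-carbonyldioxy-β-cyclogeranyl phenyl sulfone, cis-fused cyclic carbonate of 10 | O=S(=O)(CC1=C(C)[C@@H]2OC(=O)O[C@@H]2CC1(C)C)c1ccccc1 | intermediate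
10 | (3R,4S)-3,4-dihydroxy-β-cyclogeranyl phenyl sulfone, (1R,2S)-3,5,5-trimethyl-4-(phenylsulfonylmethyl)cyclohex-3-ene-1,2-diol (cis) | O=S(=O)(CC1=C(C)[C@H](O)[C@H](O)CC1(C)C)c1ccccc1 | intermediate
11 | (3R,4S)-3,4-bis(tert-butyldimethylsilyloxy)-β-cyclogeranyl phenyl sulfone | O=S(=O)(CC1=C(C)[C@H](O[Si](C)(C)C(C)(C)C)[C@H](O[Si](C)(C)C(C)(C)C)CC1(C)C)c1ccccc1 | intermediate
12 | geranyltriphenylphosphonium bromide | CC(C)=CCC/C(C)=C/C[P+](c1ccccc1)(c1ccccc1)c1ccccc1.[Br-] | intermediate
13 | crocetindial, (2E,4E,6E,8E,10E,12E,14E)-2,6,11,15-tetramethylhexadeca-2,4,6,8,10,12,14-heptaenedial | O=C/C(C)=C/C=C/C(C)=C/C=C/C=C(C)/C=C/C=C(C)/C=O | starting material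
14 | geranylidenetriphenylphosphorane (ylide of 12) | CC(C)=CCC/C(C)=C/C=P(c1ccccc1)(c1ccccc1)c1ccccc1 | intermediate (not isolated)
15 | apo-8'-lycopenal, all-E 2,6,11,15,19,23-hexamethyltetracosa-2,4,6,8,10,12,14,16,18,22-decaenal | CC(C)=CCC/C(C)=C/C=C/C(C)=C/C=C/C(C)=C/C=C/C=C(C)/C=C/C=C(C)/C=O | intermediate
16 | apo-8'-lycopenol, the primary allylic alcohol of 15 | CC(C)=CCC/C(C)=C/C=C/C(C)=C/C=C/C(C)=C/C=C/C=C(C)/C=C/C=C(C)/CO | intermediate
17 | apo-8'-lycopenyl bromide, the primary allylic bromide of 16 | CC(C)=CCC/C(C)=C/C=C/C(C)=C/C=C/C(C)=C/C=C/C=C(C)/C=C/C=C(C)/CBr | intermediate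
18 | C7-lithio derivative of 11 | [Li+].O=S(=O)([CH-]C1=C(C)[C@H](O[Si](C)(C)C(C)(C)C)[C@H](O[Si](C)(C)C(C)(C)C)CC1(C)C)c1ccccc1 | intermediate (not isolated)
19 | (3R,4S)-3,4-bis(tert-butyldimethylsilyloxy)-7-phenylsulfonyl-7,8-dihydro-β,ψ-carotene, both C7 epimers | CC(C)=CCC/C(C)=C/C=C/C(C)=C/C=C/C(C)=C/C=C/C=C(C)/C=C/C=C(C)/CC(C1=C(C)[C@H](O[Si](C)(C)C(C)(C)C)[C@H](O[Si](C)(C)C(C)(C)C)CC1(C)C)S(=O)(=O)c1ccccc1 | intermediate
20 | (3R,4S)-3,4-bis(tert-butyldimethylsilyloxy)-β,ψ-carotene, all-E | CC(C)=CCC/C(C)=C/C=C/C(C)=C/C=C/C(C)=C/C=C/C=C(C)/C=C/C=C(C)/C=C/C1=C(C)[C@H](O[Si](C)(C)C(C)(C)C)[C@H](O[Si](C)(C)C(C)(C)C)CC1(C)C | intermediate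
21 | (3R,4S)-β,ψ-carotene-3,4-diol, all-E (CNP0310445.2) | CC(C)=CCC/C(C)=C/C=C/C(C)=C/C=C/C(C)=C/C=C/C=C(C)/C=C/C=C(C)/C=C/C1=C(C)[C@H](O)[C@H](O)CC1(C)C | target

**Step count**

Total: 15 steps. Longest linear sequence: 11 steps (steps 1–8, then 13–15).

**Steps most likely to fail**

1. Step 12 (with its use in step 13). The nonaenyl bromide may ionise, eliminate or take up an electron from the carbanion faster than it is C-alkylated, so that the C30 unit is lost before C7–C8 exists. The fallback avoids any polyenyl halide and sets out from sulfone 11 and aldehyde 15. Lithiated 11 (n-BuLi, THF, −78 °C) is added to 15 and the alkoxide is trapped with benzoyl chloride to give the β-benzoyloxy sulfone F1 as a diastereomer mixture. Reductive elimination with SmI2/HMPA in THF at −78 °C (Julia–Lythgoe olefination) should then give the E C7=C8 olefin. This returns to the route at compound 20, and steps 11–14 fall away.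

2. Step 5. Oxygen transfer to the ring diene may show poor facial selectivity, and the acid-sensitive vinyl epoxide may open or rearrange during isolation. The fallback sets out from diene 7 and makes the cis-diol by osmium chemistry, followed by resolution. Upjohn dihydroxylation (OsO4 2 mol %, NMO, acetone/water) should attack only the disubstituted C3=C4 bond and give the racemic cis-diol F2. Esterification with (S)-O-methylmandelic acid (DCC, DMAP, CH2Cl2) gives two diastereomeric diesters, the bis-mandelate of the (3R,4S)-diol F3 and the bis-mandelate of the (3S,4R)-diol F4, which are separated by chromatography or crystallisation and assigned by X-ray analysis against the known mandelate centre. Methanolysis of F3 (K2CO3, MeOH) returns to the route at diol 10, and steps 5–7 fall away.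

3. Step 4. Hydrogen abstraction may also occur at the C18 methyl group, a second bromination may follow, and loss of HBr may run as a 1,4-elimination through the acidic C7 hydrogens to a dienyl sulfone instead of the ring diene. The fallback sets out from sulfone 5 and reaches the diene through the C4 alcohol. Allylic oxidation (CrO3, 3,5-dimethylpyrazole, CH2Cl2, −20 °C) should give the 4-oxo sulfone F5. Luche reduction (NaBH4, CeCl3·7H2O, MeOH, 0 °C) gives the racemic 4-hydroxy sulfone F6. Syn-dehydration with the Burgess reagent (toluene, 60 °C) is an intramolecular elimination that can reach only a C3 hydrogen, and it returns to the route at diene 7.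

Further compounds
F1 | step 12 | (3R,4S)-8-benzoyloxy-3,4-bis(tert-butyldimethylsilyloxy)-7-phenylsulfonyl-7,8-dihydro-β,ψ-carotene (C7/C8 diastereomers) | CC(C)=CCC/C(C)=C/C=C/C(C)=C/C=C/C(C)=C/C=C/C=C(C)/C=C/C=C(C)/C(OC(=O)c1ccccc1)C(C1=C(C)[C@H](O[Si](C)(C)C(C)(C)C)[C@H](O[Si](C)(C)C(C)(C)C)CC1(C)C)S(=O)(=O)c1ccccc1
F2 | step 5 | racemic cis-3,4-dihydroxy-β-cyclogeranyl phenyl sulfone (both enantiomers) | O=S(=O)(CC1=C(C)[C@H](O)[C@H](O)CC1(C)C)c1ccccc1.O=S(=O)(CC1=C(C)[C@@H](O)[C@@H](O)CC1(C)C)c1ccccc1
F3 | step 5 | bis[(S)-O-methylmandelate] of the (3R,4S)-diol sulfone | O=S(=O)(CC1=C(C)[C@H](OC(=O)[C@@H](OC)c2ccccc2)[C@H](OC(=O)[C@@H](OC)c2ccccc2)CC1(C)C)c1ccccc1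
F4 | step 5 | bis[(S)-O-methylmandelate] of the (3S,4R)-diol sulfone | O=S(=O)(CC1=C(C)[C@@H](OC(=O)[C@@H](OC)c2ccccc2)[C@@H](OC(=O)[C@@H](OC)c2ccccc2)CC1(C)C)c1ccccc1
F5 | step 4 | 4-oxo-β-cyclogeranyl phenyl sulfone | CC1=C(CS(=O)(=O)c2ccccc2)C(C)(C)CCC1=O
F6 | step 4 | racemic 4-hydroxy-β-cyclogeranyl phenyl sulfone | CC1=C(CS(=O)(=O)c2ccccc2)C(C)(C)CCC1O
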